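**Plan**
- Retrosynthesis: after loss of two MOM ethers, ring C is cut at O1–C2 and at C4–C3 in one stroke. This gives a ring A salicylaldehyde (6) and benzofuran 2,3-oxide (8). Aldehyde 6 is taken back through formyl, prenyl and the C8a oxygen to 2-methoxyresorcinol.
- Enabling feature: the 2'-OH of ring B is ortho to C2, so ring B, C2, C3 and the C3 oxygen are the atoms of benzofuran oxide, a masked o-quinone methide aldehyde that is electrophilic at C2 and at C3. O1–C8a–C4a–C4 of ring A is a salicylaldehyde, nucleophilic at O1 and, after carbene polarity reversal, at C4.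
- Forward: ring A is dressed in four steps (MOM, C–H borylation/oxidation, C-prenylation, ortho-formylation) and benzofuran is epoxidised. Ring C is then closed last by an oxa-Michael/cross-benzoin annulation that is a pure isomerising addition, and MOM removal ends the route.
- Stereochemistry: C3 comes from the chiral triazolylidene (face selection at the C3 formyl group). C2 follows by thermodynamic relay to the trans-diequatorial (2R,3R) isomer through the reversible quinone methide chemistry at C2.

Key step: step 6

Remark 1: the (5aR,10bS) antipode of the triazolium salt is assumed to be the one whose carbene–aldehyde adduct attacks the Si face of the C3 formyl group; if the sense proves opposite, the (5aS,10bR) antipode is used and nothing else changes.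
Remark 2: benzofuran 2,3-oxide is assumed to be accessible by low-temperature dimethyldioxirane epoxidation and to be handled only cold and in solution, as for this class of labile oxides.

**Route**

Step 1
Reactants: 1 2-methoxybenzene-1,3-diol (2-methoxyresorcinol)
Product: 2 2-methoxy-1,3-bis(methoxymethoxy)benzene
Conditions: MOMCl (2.5 equiv), iPr2NEt (3 equiv), CH2Cl2, 0 °C → rt
Reagents that add atoms: chloromethyl methyl ether, COCCl
Why: Williamson-type alkylation of both phenols gives the bis-MOM ether, which masks the future C5 and C7 oxygens for the whole route.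

Step 2
Reactants: 2 2-methoxy-1,3-bis(methoxymethoxy)benzene
Product: 4 4-methoxy-3,5-bis(methoxymethoxy)phenol, via aryl pinacol boronate 3 (not isolated)
Conditions: [Ir(OMe)(cod)]2 (1.5 mol %), 4,4'-di-tert-butyl-2,2'-bipyridine (3 mol %), B2pin2 (1.0 equiv), THF, 80 °C; then 30% H2O2, aq. NaOH, 0 °C → rt
Reagents that add atoms: hydrogen peroxide, OO; bis(pinacolato)diboron, B1(OC(C)(C)C(C)(C)O1)B1OC(C)(C)C(C)(C)O1 (its boron is present in 3 only)
Why: sterically controlled iridium-catalysed aromatic C–H borylation should occur at the only C–H without an ortho substituent, and oxidation of the C–B bond then gives the single free phenol that becomes O1.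

Step 3
Reactants: 4 4-methoxy-3,5-bis(methoxymethoxy)phenol
Product: 5 4-methoxy-3,5-bis(methoxymethoxy)-2-(3-methylbut-2-en-1-yl)phenol
Conditions: NaH (1.05 equiv), toluene, 0 °C; prenyl bromide (1.0 equiv), 0 °C → rt
Reagents that add atoms: prenyl bromide (1-bromo-3-methylbut-2-ene), CC(C)=CCBr
Why: ortho C-alkylation of a sodium phenoxide as a tight ion pair in a non-polar solvent should place the prenyl group on one of the two equivalent ortho carbons, so only mono- against di-alkylation has to be held by stoichiometry.

Step 4
Reactants: 5 4-methoxy-3,5-bis(methoxymethoxy)-2-(3-methylbut-2-en-1-yl)phenol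
Product: 6 2-hydroxy-5-methoxy-4,6-bis(methoxymethoxy)-3-(3-methylbut-2-en-1-yl)benzaldehyde
Conditions: MgCl2 (2 equiv), Et3N (4 equiv), paraformaldehyde (6 equiv), MeCN, reflux
Reagents that add atoms: formaldehyde (as paraformaldehyde), C=O
Why: in the magnesium-mediated ortho-formylation of phenols (Casnati–Skattebøl reaction) the magnesium phenoxide delivers formaldehyde to the only free ortho position and a second formaldehyde oxidises the benzylic alkoxide by hydride transfer.

Step 5
Reactants: 7 1-benzofuran
Product: 8 benzofuran 2,3-oxide (1a,6b-dihydrooxireno[2,3-b][1]benzofuran, racemic)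
Conditions: dimethyldioxirane (1.1 equiv, freshly prepared acetone solution), CH2Cl2, −78 → −40 °C; volatiles removed below −30 °C, residue taken up in cold THF and used at once
Reagents that add atoms: dimethyldioxirane, CC1(C)OO1
Why: electrophilic epoxidation of the enol ether double bond by a neutral, non-nucleophilic oxidant should give the labile oxide with acetone as the only by-product; its stereocentres are erased in step 6.

Step 6
Reactants: 6 2-hydroxy-5-methoxy-4,6-bis(methoxymethoxy)-3-(3-methylbut-2-en-1-yl)benzaldehyde; 8 benzofuran 2,3-oxide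
Product: 11 (2R,3R)-3-hydroxy-2-(2-hydroxyphenyl)-6-methoxy-5,7-bis(methoxymethoxy)-8-(3-methylbut-2-en-1-yl)-2,3-dihydro-4H-chromen-4-one, via quinone methide aldehyde 9 (not isolated), via aryloxy aldehyde 10 (not isolated)
Conditions: iPr2NEt (1.5 equiv), 4 Å molecular sieves, THF, −40 → 0 °C; then (5aR,10bS)-2-(pentafluorophenyl)-5a,10b-dihydro-4H,6H-indeno[2,1-b][1,2,4]triazolo[4,3-d][1,4]oxazin-2-ium tetrafluoroborate (15 mol %), 0 °C → rt
Reagents that add atoms: none
Why: Proposed new method: the amine opens 8 to its valence isomer 9, an o-quinone methide whose exocyclic carbon (the future C2) takes up the only free phenoxide of 6 with rearomatisation of ring B (oxa-Michael type, O1–C2) to give racemic 10, which rests as a benzofuranol lactol; the triazolylidene then adds to the aromatic formyl group, and the resulting carbene–aldehyde adduct, an acyl anion equivalent nucleophilic at C4, attacks the C3 formyl carbon (C4–C3) before the carbene leaves the ketol. The closest known reaction types are the trapping of o-quinone methides by phenols and the carbene-catalysed intramolecular crossed benzoin that gives 3-hydroxychroman-4-ones. Ring C closes in the 6-exo-trig mode at the C3 carbonyl. C3 is set by the chiral carbene, chosen to deliver C4 to the Si face of the C3 formyl group (3R), and C2 is set by thermodynamic relay from C3, because 10 epimerises through reversion to 9 and through its enol and the product can still equilibrate at C2 by 2'-phenoxide-assisted ionisation of C2–O1, so that the trans-diequatorial (2R,3R) isomer should accumulate. The step needs (a) O-alkylation by the C8a oxygen only, secured by the MOM ethers on the C5 and C7 oxygens, (b) attack at the benzylic and not the acetal carbon of 8, secured by the ortho oxygen of ring B that makes this carbon a quinone methide terminus, and (c) the aromatic aldehyde as acyl donor, favoured by lactol masking of the aliphatic formyl group.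

Step 7
Reactants: 11 (2R,3R)-3-hydroxy-2-(2-hydroxyphenyl)-6-methoxy-5,7-bis(methoxymethoxy)-8-(3-methylbut-2-en-1-yl)-2,3-dihydro-4H-chromen-4-one
Product: 12 floranol, (2R,3R)-3,5,7-trihydroxy-2-(2-hydroxyphenyl)-6-methoxy-8-(3-methylbut-2-en-1-yl)-2,3-dihydro-4H-chromen-4-one
Conditions: 3 M aq. HCl/MeOH (1:5), 40 °C, stopped as soon as 11 is consumed
Reagents that add atoms: none
Why: acid-catalysed acetal exchange with methanol should remove both MOM groups while the trans-diequatorial stereocentres, already the thermodynamic arrangement, and the prenyl group tolerate brief dilute acid.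

**Compound list**

1 | 2-methoxybenzene-1,3-diol | COc1c(O)cccc1O | starting material
2 | 2-methoxy-1,3-bis(methoxymethoxy)benzene | COCOc1cccc(OCOC)c1OC | intermediate
3 | 2-[4-methoxy-3,5-bis(methoxymethoxy)phenyl]-4,4,5,5-tetramethyl-1,3,2-dioxaborolane | COCOc1cc(B2OC(C)(C)C(C)(C)O2)cc(OCOC)c1OC | intermediate
4 | 4-methoxy-3,5-bis(methoxymethoxy)phenol | COCOc1cc(O)cc(OCOC)c1OC | intermediate
5 | 4-methoxy-3,5-bis(methoxymethoxy)-2-(3-methylbut-2-en-1-yl)phenol | COCOc1cc(O)c(CC=C(C)C)c(OCOC)c1OC | intermediate
6 | 2-hydroxy-5-methoxy-4,6-bis(methoxymethoxy)-3-(3-methylbut-2-en-1-yl)benzaldehyde | COCOc1c(C=O)c(O)c(CC=C(C)C)c(OCOC)c1OC | intermediate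
7 | 1-benzofuran | c1ccc2occc2c1 | starting material
8 | benzofuran 2,3-oxide (racemic) | c1ccc2c(c1)OC1OC12 | intermediate
9 | (6-oxocyclohexa-2,4-dien-1-ylidene)acetaldehyde | O=CC=C1C=CC=CC1=O | intermediate
10 | 2-[1-(2-hydroxyphenyl)-2-oxoethoxy]-5-methoxy-4,6-bis(methoxymethoxy)-3-(3-methylbut-2-en-1-yl)benzaldehyde (racemic, drawn as the open form of its lactol) | COCOc1c(C=O)c(OC(C=O)c2ccccc2O)c(CC=C(C)C)c(OCOC)c1OC | intermediate
11 | (2R,3R)-3-hydroxy-2-(2-hydroxyphenyl)-6-methoxy-5,7-bis(methoxymethoxy)-8-(3-methylbut-2-en-1-yl)-2,3-dihydro-4H-chromen-4-one | COc1c(OCOC)c(CC=C(C)C)c2c(c1OCOC)C(=O)[C@H](O)[C@@H](c1ccccc1O)O2 | intermediate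
12 | floranol | COc1c(O)c(CC=C(C)C)c2c(c1O)C(=O)[C@H](O)[C@@H](c1ccccc1O)O2 | target

**Count**

Total steps: 7. Longest linear sequence: 6 steps (steps 1, 2, 3, 4, 6, 7); step 5 is the one-step side branch.

**Steps most likely to fail**

Step 6 (Proposed new method). The carbene may add to the more electrophilic aliphatic formyl group of 10 instead of the hindered, electron-rich aromatic one. The ketol would then form in the transposed sense and reach the conjugated ketone only by enediol tautomerism, with C3 set by uncontrolled protonation and loss of enantiocontrol. The carbene may also be captured by 9, or the cyclisation may be too slow to outrun base-induced decay of 10.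

Fallback by known chemistry, setting out from 6 and returning at 12:
- Addition of MeMgBr (THF, −78 → 0 °C) should give 1-[2-hydroxy-5-methoxy-4,6-bis(methoxymethoxy)-3-(3-methylbut-2-en-1-yl)phenyl]ethan-1-ol F1.
- Oxidation with MnO2 (CH2Cl2) should give 1-[2-hydroxy-5-methoxy-4,6-bis(methoxymethoxy)-3-(3-methylbut-2-en-1-yl)phenyl]ethan-1-one F2.
- Claisen–Schmidt condensation with commercial 2-(methoxymethoxy)benzaldehyde (KOH, EtOH) should give the (E)-2'-hydroxychalcone F3.
- Silylation (TBSOTf, 2,6-lutidine) should give the 2'-O-TBS chalcone F4.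
- Juliá–Colonna epoxidation (poly-L-leucine, urea–hydrogen peroxide, DBU, THF) is chemoselective for the enone over the prenyl group and is expected to give the (αR,βS)-epoxy ketone F5.
- HF·pyridine (THF, 0 °C → rt) should remove the silyl group and let the freed phenol open the epoxide at the benzylic carbon with inversion (6-endo), giving the 5,7,2'-tri-O-MOM dihydroflavonol F6.
- F6 is deprotected under the conditions of step 7 to give 12.

Step 5. The oxide may rearrange by hydride shift to a benzofuranone, or its valence isomer 9 may oligomerise, before it meets the phenoxide.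

Fallback, setting out from 7 and returning at 11: NBS in aqueous THF at 0 °C should give trans-3-bromo-2,3-dihydro-1-benzofuran-2-ol F7, a bench-handled ring-chain tautomer of bromo(2-hydroxyphenyl)acetaldehyde. F7 replaces 8 in step 6 with iPr2NEt raised to 2.5 equiv. Base-induced 1,4-elimination of HBr from the phenoxide, the classical generation of o-quinone methides from o-hydroxybenzyl halides, gives 9 in the flask, and the sequence continues through 10 to 11.

Step 3. O-alkylation and double alkylation may compete with the wanted mono-C-alkylation.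

Fallback, setting out from 4 and returning at 5: alkylation with 3-chloro-3-methylbut-1-yne (DBU, CuCl2 cat., MeCN, 0 °C) should give 2-methoxy-1,3-bis(methoxymethoxy)-5-[(2-methylbut-3-yn-2-yl)oxy]benzene F8. Semihydrogenation (H2, Pd/CaCO3 poisoned with Pb(OAc)2, quinoline, EtOAc) should give 2-methoxy-1,3-bis(methoxymethoxy)-5-[(2-methylbut-3-en-2-yl)oxy]benzene F9. Heating F9 in N,N-diethylaniline (about 120 °C) should deliver the prenyl group to the ortho carbon by aromatic Claisen rearrangement, giving 5.

**Further compounds**

F1 | step 6 | 1-[2-hydroxy-5-methoxy-4,6-bis(methoxymethoxy)-3-(3-methylbut-2-en-1-yl)phenyl]ethan-1-ol (racemic) | CC(O)c1c(O)c(CC=C(C)C)c(OCOC)c(OC)c1OCOC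
F2 | step 6 | 1-[2-hydroxy-5-methoxy-4,6-bis(methoxymethoxy)-3-(3-methylbut-2-en-1-yl)phenyl]ethan-1-one | CC(=O)c1c(O)c(CC=C(C)C)c(OCOC)c(OC)c1OCOC
F3 | step 6 | (E)-1-[2-hydroxy-5-methoxy-4,6-bis(methoxymethoxy)-3-(3-methylbut-2-en-1-yl)phenyl]-3-[2-(methoxymethoxy)phenyl]prop-2-en-1-one | O=C(/C=C/c1ccccc1OCOC)c1c(O)c(CC=C(C)C)c(OCOC)c(OC)c1OCOC
F4 | step 6 | (E)-1-[2-(tert-butyldimethylsilyloxy)-5-methoxy-4,6-bis(methoxymethoxy)-3-(3-methylbut-2-en-1-yl)phenyl]-3-[2-(methoxymethoxy)phenyl]prop-2-en-1-one | O=C(/C=C/c1ccccc1OCOC)c1c(O[Si](C)(C)C(C)(C)C)c(CC=C(C)C)c(OCOC)c(OC)c1OCOC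
F5 | step 6 | [2-(tert-butyldimethylsilyloxy)-5-methoxy-4,6-bis(methoxymethoxy)-3-(3-methylbut-2-en-1-yl)phenyl]{(2R,3S)-3-[2-(methoxymethoxy)phenyl]oxiran-2-yl}methanone | O=C([C@@H]1O[C@H]1c1ccccc1OCOC)c1c(O[Si](C)(C)C(C)(C)C)c(CC=C(C)C)c(OCOC)c(OC)c1OCOC
F6 | step 6 | (2R,3R)-3-hydroxy-6-methoxy-5,7-bis(methoxymethoxy)-2-[2-(methoxymethoxy)phenyl]-8-(3-methylbut-2-en-1-yl)-2,3-dihydro-4H-chromen-4-one | COc1c(OCOC)c(CC=C(C)C)c2c(c1OCOC)C(=O)[C@H](O)[C@@H](c1ccccc1OCOC)O2
F7 | step 5 | trans-3-bromo-2,3-dihydro-1-benzofuran-2-ol (racemic) | OC1Oc2ccccc2C1Br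
F8 | step 3 | 2-methoxy-1,3-bis(methoxymethoxy)-5-[(2-methylbut-3-yn-2-yl)oxy]benzene | COCOc1cc(OC(C)(C)C#C)cc(OCOC)c1OC
F9 | step 3 | 2-methoxy-1,3-bis(methoxymethoxy)-5-[(2-methylbut-3-en-2-yl)oxy]benzene | COCOc1cc(OC(C)(C)C=C)cc(OCOC)c1OC
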